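**Retrosynthetic overview**
1. Ring D is closed last, by 5-exo-dig carbocyclisation of a regiodefined C12 silyl enol ether onto a C8 propargyl arm. The 2β,3β-diol is installed just before that, while the 2-ene is the only electron-rich alkene.
2. Ring B and the 19,10-lactone form together, by reductive coupling of a ring A ketone (C10) with one arm of a cyclohexadienone (C9) followed by lactonisation of the alkoxide.
3. Ring C starts as a phenol. C6–C8 comes from ester α-arylation, and quaternary C8 from oxidative dearomatising propargylation.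
4. Ring A comes from Birch reduction–methylation of a 3-methoxyhomophthalate. A menthyl ester serves as the handle for separating the C4 epimers.
5. Order of ring formation: A (from arene), C (from arene), B plus lactone, D.

Assumption: gibberellane numbering (C1 to C19) is used for all intermediates. The two C4 epimers formed in step 3 are taken to be separable on silica or by crystallisation and assignable by X-ray analysis.

**Step 1**
Reactants: 1 3-methoxy-2-methylbenzoic acid; 2 (−)-menthol
Product: 3 (−)-menthyl 3-methoxy-2-methylbenzoate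
Conditions: DCC, DMAP (cat.), CH2Cl2, 0 °C to rt
Reagents that add atoms: none
Why: Steglich esterification attaches a cheap chiral alcohol that later allows separation of the C4 epimers and finally acts as the leaving group of the lactonisation; no new stereocentre is formed.

**Step 2**
Reactants: 3 (−)-menthyl 3-methoxy-2-methylbenzoate
Product: 5 2-[2-methoxy-6-(menthyloxycarbonyl)phenyl]acetic acid, via benzylic lithium species 4 (not isolated)
Conditions: LiN(i-Pr)2 (2.2 equiv), THF, −78 °C; CO2 (g); 1 M HCl
Reagents that add atoms: carbon dioxide, O=C=O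
Why: Lateral lithiation of an ortho-toluate followed by carboxylation installs C6–C7, the bulky menthyl ester suppressing self-condensation of the anion; no stereocentre is formed.

**Step 3**
Reactants: 5 2-[2-methoxy-6-(menthyloxycarbonyl)phenyl]acetic acid
Product: 8 menthyl (1R)-3-methoxy-2-(2-methoxy-2-oxoethyl)-1-methylcyclohexa-2,5-diene-1-carboxylate, via dipotassium dienolate carboxylate 6 (not isolated), via C4-methylated potassium carboxylate 7 (not isolated)
Conditions: KOt-Bu (1.0 equiv), THF; K (2.2 equiv), NH3, −78 °C; isoprene; MeI (4 equiv), −78 °C to rt, then DMF, rt; separation of C4 epimers on SiO2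
Reagents that add atoms: iodomethane, CI
Why: Birch reduction–alkylation in which the benzoate ring takes up two electrons, is protonated para at C1 by the tert-butanol liberated in situ and is methylated at C4, while the side-chain carboxylate is neither reduced nor enolised and is esterified by the excess MeI; little induction from menthol is expected, so C4 forms as two diastereomers and the (1R) isomer is isolated, which fixes the absolute configuration.

**Step 4**
Reactants: 8 menthyl (1R)-3-methoxy-2-(2-methoxy-2-oxoethyl)-1-methylcyclohexa-2,5-diene-1-carboxylate; 9 (4-bromophenoxy)(tert-butyl)dimethylsilane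
Product: 11 menthyl (1R)-6-[1-(4-hydroxyphenyl)-2-methoxy-2-oxoethyl]-1-methyl-5-oxocyclohex-2-ene-1-carboxylate, via α-aryl ester silyl ether 10 (not isolated)
Conditions: LiN(SiMe3)2 (2.4 equiv), Pd(dba)2 (3 mol %), P(t-Bu)3 (6 mol %), toluene, rt; then 48 % aq HF, MeCN, 0 °C
Reagents that add atoms: water, O
Why: Palladium-catalysed ester enolate α-arylation (Buchwald–Hartwig type) makes the C6–C8 bond, and aqueous HF then removes the silyl group and hydrolyses the enol ether to the unconjugated C10 ketone; C5 and C6 arise as an epimerisable mixture that is settled later.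

**Step 5**
Reactants: 11 menthyl (1R)-6-[1-(4-hydroxyphenyl)-2-methoxy-2-oxoethyl]-1-methyl-5-oxocyclohex-2-ene-1-carboxylate; 12 trimethyl(propa-1,2-dienyl)silane
Product: 13 menthyl (1R)-6-{2-methoxy-2-oxo-1-[4-oxo-1-(prop-2-ynyl)cyclohexa-2,5-dienyl]ethyl}-1-methyl-5-oxocyclohex-2-ene-1-carboxylate
Conditions: PhI(OAc)2 (1.1 equiv), 12 (5 equiv), (CF3)2CHOH, 0 °C
Reagents that add atoms: none
Why: Proposed new method: PhI(OAc)2 in (CF3)2CHOH turns the phenol into a phenoxenium-type cation whose para carbon C8 is attacked by the CH2 terminus of the allenylsilane (SE2' with loss of the silyl group to acetate) to give the propargyl-bearing quaternary carbon, the closest known reaction type being the oxidative Hosomi–Sakurai allylation of 4-alkylphenols with allyltrimethylsilane; C8 is not yet stereogenic because its two enone arms are identical.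

**Step 6 (key step)**
Reactants: 13 menthyl (1R)-6-{2-methoxy-2-oxo-1-[4-oxo-1-(prop-2-ynyl)cyclohexa-2,5-dienyl]ethyl}-1-methyl-5-oxocyclohex-2-ene-1-carboxylate
Product: 15 enone lactone (rings A B C plus 19,10-lactone; 2-ene; 13-en-12-one; 8β-propargyl; 5β-H; 6β-CO2Me; 9β-H; 10α-O), via tertiary hydroxy menthyl ester 14 (not isolated)
Conditions: SmI2 (2.2 equiv), t-BuOH (2.2 equiv), THF, −78 °C to rt
Reagents that add atoms: none
Why: Samarium diiodide ketone–enone reductive cyclisation (ketyl–olefin type) followed by lactonisation: two electrons join C10 to the β-carbon C9 of one enone arm in a 5-exo mode, the tether forces C10 onto the C6 face of ring C (9β-H cis to the propargyl arm), the new bond forms equatorially on ring A because axial approach is blocked by the axial C19 ester that also chelates trivalent samarium, so O10 is axial and syn to C19 and expels mentholate, the arm that places C11 next to O10 rather than next to C1H2 reacts (fixing C8), and C5 and C6 end as 5β-H and 6β-ester, the arrangement with the side chain equatorial on ring A and the ester trans to C4.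

**Step 7**
Reactants: 15 enone lactone
Product: 16 2β,3β-diol enone lactone
Conditions: OsO4 (2 mol %), NMO (1.2 equiv), acetone/H2O, 0 °C
Reagents that add atoms: N-methylmorpholine N-oxide, C[N+]1([O-])CCOCC1; water, O; osmium tetroxide (oxygen carrier), O=[Os](=O)(=O)=O
Why: Upjohn dihydroxylation, in which the 2-ene is the only electron-rich alkene (enone and alkyne react much more slowly) and OsO4 adds suprafacially from the β face opposite the lactone bridge, setting 2β-OH and 3β-OH.

**Step 8**
Reactants: 16 2β,3β-diol enone lactone
Product: 18 methyl ester of the target, via tris(trimethylsilyl) enol ether 17 (not isolated)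
Conditions: K[HB(s-Bu)3] (1.1 equiv), THF, −78 °C; Me3SiCl, Et3N; then Ph3PAuCl (5 mol %), AgBF4 (5 mol %), CH2Cl2/MeOH 10:1, rt; citric acid, MeOH
Reagents that add atoms: none
Why: 1,4-Hydride addition to the β-unsubstituted enone gives regiospecifically the C12–C13 enolate, trapped as its silyl enol ether, and the cationic monovalent gold catalyst then triggers a Conia-ene type 5-exo-dig carbocyclisation onto the axial propargyl arm, a bridging mode that allows only one configuration at C13 and leaves the 16-methylene group after protodeauration.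

**Step 9**
Reactants: 18 methyl ester of the target
Product: 19 target CNP0307952.1 (2β,3β,10-trihydroxy-12-oxo-20-norgibberell-16-ene-7,19-dioic acid 19,10-lactone)
Conditions: n-PrSLi (5 equiv), HMPA, rt; 1 M HCl
Reagents that add atoms: none
Why: SN2 demethylation of the hindered C7 ester by thiolate in a dipolar aprotic medium frees the acid without aqueous base, so the lactone, the retro-aldol-prone 3β-hydroxy group and C6 stay untouched.

**Compound list**
1 | 3-methoxy-2-methylbenzoic acid | COc1cccc(C(=O)O)c1C | starting material
2 | (−)-menthol, (1R,2S,5R)-2-isopropyl-5-methylcyclohexanol | C[C@@H]1CC[C@H]([C@@H](C1)O)C(C)C | starting material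
3 | (−)-menthyl 3-methoxy-2-methylbenzoate | COc1cccc(C(=O)O[C@@H]2C[C@H](C)CC[C@H]2C(C)C)c1C | intermediate
4 | benzylic lithium species of 3 | [Li]Cc1c(OC)cccc1C(=O)O[C@@H]1C[C@H](C)CC[C@H]1C(C)C | intermediate
5 | 2-[2-methoxy-6-(menthyloxycarbonyl)phenyl]acetic acid | COc1cccc(C(=O)O[C@@H]2C[C@H](C)CC[C@H]2C(C)C)c1CC(=O)O | intermediate
6 | dipotassium dienolate carboxylate from Birch reduction of 5 | COC1=C(CC(=O)[O-])C(=C([O-])O[C@@H]2C[C@H](C)CC[C@H]2C(C)C)C=CC1.[K+].[K+] | intermediate
7 | C4-methylated potassium carboxylate (both C4 epimers) | COC1=C(CC(=O)[O-])C(C)(C(=O)O[C@@H]2C[C@H](C)CC[C@H]2C(C)C)C=CC1.[K+] | intermediate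
8 | menthyl (1R)-3-methoxy-2-(2-methoxy-2-oxoethyl)-1-methylcyclohexa-2,5-diene-1-carboxylate | COC1=C(CC(=O)OC)[C@](C)(C(=O)O[C@@H]2C[C@H](C)CC[C@H]2C(C)C)C=CC1 | intermediate
9 | (4-bromophenoxy)(tert-butyl)dimethylsilane | CC(C)(C)[Si](C)(C)Oc1ccc(Br)cc1 | starting material
10 | α-aryl ester silyl ether (C6 epimers) | COC1=C(C(C(=O)OC)c2ccc(O[Si](C)(C)C(C)(C)C)cc2)[C@](C)(C(=O)O[C@@H]2C[C@H](C)CC[C@H]2C(C)C)C=CC1 | intermediate
11 | phenol keto diester (C4 fixed; C5 and C6 epimerisable mixture) | O=C1CC=C[C@@](C)(C(=O)O[C@@H]2C[C@H](C)CC[C@H]2C(C)C)C1C(C(=O)OC)c1ccc(O)cc1 | intermediate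
12 | trimethyl(propa-1,2-dienyl)silane | C=C=C[Si](C)(C)C | starting material
13 | keto dienone with C8 propargyl group (C4 fixed; C5 and C6 epimerisable mixture) | O=C1CC=C[C@@](C)(C(=O)O[C@@H]2C[C@H](C)CC[C@H]2C(C)C)C1C(C(=O)OC)C1(CC#C)C=CC(=O)C=C1 | intermediate
14 | tertiary hydroxy menthyl ester (ring B closed; 10α-OH) | C#CC[C@]12C=CC(=O)C[C@H]1[C@]1(O)CC=C[C@@](C)(C(=O)O[C@@H]3C[C@H](C)CC[C@H]3C(C)C)[C@H]1[C@@H]2C(=O)OC | intermediate
15 | enone lactone (2-ene; 13-en-12-one; 8β-propargyl; 7-methyl ester) | C#CC[C@]12C=CC(=O)C[C@H]1[C@@]13CC=C[C@@](C)(C(=O)O1)[C@H]3[C@@H]2C(=O)OC | intermediate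
16 | 2β,3β-diol enone lactone | C#CC[C@]12C=CC(=O)C[C@H]1[C@@]13C[C@H](O)[C@H](O)[C@@](C)(C(=O)O1)[C@H]3[C@@H]2C(=O)OC | intermediate
17 | tris(trimethylsilyl) derivative (C12–C13 silyl enol ether; 2,3-bis-silyl ether) | C#CC[C@]12CC=C(O[Si](C)(C)C)C[C@H]1[C@@]13C[C@H](O[Si](C)(C)C)[C@H](O[Si](C)(C)C)[C@@](C)(C(=O)O1)[C@H]3[C@@H]2C(=O)OC | intermediate
18 | methyl ester of the target | C=C1C[C@]23C[C@H]1C(=O)C[C@H]2[C@@]12C[C@H](O)[C@H](O)[C@@](C)(C(=O)O1)[C@H]2[C@@H]3C(=O)OC | intermediate
19 | CNP0307952.1 | C=C1C[C@]23C[C@H]1C(=O)C[C@H]2[C@@]12C[C@H](O)[C@H](O)[C@@](C)(C(=O)O1)[C@H]2[C@@H]3C(=O)O | target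

Total step count: 9. Longest linear sequence: 9 steps (from 1).

**Steps most likely to fail**

Step 6 is the riskiest. The dienone radical anion may rearomatise by expelling the C6 or the propargyl radical. The choice of enone arm, the trans A/B fusion and the C5/C6 epimer mixture may also erode the yield. The fallback sets out from 13 and comes back at 15, and it builds the lactone first and ring B second:
- 13 is heated with TsOH·H2O in wet toluene, so that the hydrated C10 ketone displaces menthol. This gives the bridged hydroxy lactone F1, in which C5 equilibrates to the epimer with the side chain equatorial.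
- SOCl2 converts F1 into the bridgehead chloro lactone F2.
- Visible-light reduction of the C–Cl bond (Ir(ppy)3, Hantzsch ester, i-Pr2NEt, MeCN) gives a bridgehead α-acyloxy radical of fixed geometry. It adds 5-exo to the dienone without the dienone ever being reduced.

Step 5 is next. Intermolecular attack of a weak carbon nucleophile at a hindered para carbon competes with quinone methide formation and with trapping by the neighbouring carbonyl oxygens. The fallback sets out from 11 and comes back at 13, and it separates oxidation from C–C bond formation: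
- 11 is oxidised with PhI(OAc)2 in MeOH to the para-quinol methyl ether F3.
- F3 is ionised with BF3·OEt2 at −78 °C in the presence of the far more nucleophilic Bu3SnCH=C=CH2, which substitutes the methoxy group at C8.

Step 8 is third. Possible failures are 1,2-reduction, enolate scrambling and alkoxide-induced retro-aldol cleavage. The fallback sets out from 16 and comes back at 18, and it replaces the preformed silyl enol ether by cooperative enamine and π-acid catalysis:
- 16 is reduced with [(Ph3P)CuH]6 in wet benzene to the saturated 12-ketone F4.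
- Pyrrolidine (20 mol %) with Cu(OTf)2 and PPh3 in MeOH then forms the less hindered C12–C13 enamine reversibly and cyclises it onto the copper-activated alkyne.

**Further compounds**
F1 | step 6 | bridged hydroxy lactone (10-hydroxy-19,10-lactone of ring A with dienone side chain) | O[C@@]12CC=C[C@@](C)(C(=O)O1)[C@H]2C(C(=O)OC)C1(CC#C)C=CC(=O)C=C1
F2 | step 6 | bridgehead chloro lactone | Cl[C@@]12CC=C[C@@](C)(C(=O)O1)[C@H]2C(C(=O)OC)C1(CC#C)C=CC(=O)C=C1
F3 | step 5 | para-quinol methyl ether of 11 | O=C1CC=C[C@@](C)(C(=O)O[C@@H]2C[C@H](C)CC[C@H]2C(C)C)C1C(C(=O)OC)C1(OC)C=CC(=O)C=C1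
F4 | step 8 | saturated 12-ketone with C8 propargyl group | C#CC[C@]12CCC(=O)C[C@H]1[C@@]13C[C@H](O)[C@H](O)[C@@](C)(C(=O)O1)[C@H]3[C@@H]2C(=O)OC
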